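**Retrosynthetic overview** (side chain numbered C1′ at the ring to C16′)
1. The quinone comes from hydroquinone dimethyl ether 19 by oxidative demethylation in the last step. No ring is built: the carbocycle is bought in aryl bromide 3 and only unmasked at the end.
2. C11′–C12′: chelation-controlled addition of the homoprenyl Grignard reagent to (R)-α-hydroxy methyl ketone 16 sets the tertiary carbinol from C10′, which is bought in (R)-malic acid.
3. C8′–C9′ (key bond): Ireland–Claisen [3,3] rearrangement of the malate-derived allyl ester 10, which also sets the 6′E olefin, followed by Barton decarboxylation.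
4. Allylic alcohol 6: aryllithium plus 6,7-epoxygeranyl chloride (aryl–C1′ bond), then epoxide-to-allylic-alcohol isomerisation.

Assumption: aryl bromide 3 is taken as a catalogue compound (otherwise two steps from 4-methoxy-2-methylphenol by ortho-bromination and O-methylation).

**Step 1**
Reactants: 1 geranyl chloride
Product: 2 3-[(3E)-5-chloro-3-methylpent-3-en-1-yl]-2,2-dimethyloxirane
Conditions: mCPBA (1.0 equiv), NaHCO3, CH2Cl2, −20 → 0 °C
Reagents that add atoms: mCPBA (3-chloroperoxybenzoic acid), OOC(=O)c1cccc(Cl)c1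
Why: Prilezhaev epoxidation goes to the remote electron-rich 6,7-olefin because the 2,3-olefin is deactivated by the allylic chloride; the new centre is racemic and is erased in step 7.

**Step 2**
Reactants: 2 3-[(3E)-5-chloro-3-methylpent-3-en-1-yl]-2,2-dimethyloxirane; 3 1-bromo-2,5-dimethoxy-3-methylbenzene
Product: 5 3-[(3E)-5-(2,5-dimethoxy-3-methylphenyl)-3-methylpent-3-en-1-yl]-2,2-dimethyloxirane, via (2,5-dimethoxy-3-methylphenyl)lithium 4 (not isolated)
Conditions: n-BuLi, THF, −78 °C (3 → 4); CuBr·SMe2 (10 mol%), then 2, −78 → 0 °C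
Reagents that add atoms: none
Why: Bromine–lithium exchange followed by copper-catalysed SN2 allylic substitution at the primary allylic chloride keeps the 2′E geometry, and the trisubstituted epoxide is inert at this temperature.

**Step 3**
Reactants: 5 3-[(3E)-5-(2,5-dimethoxy-3-methylphenyl)-3-methylpent-3-en-1-yl]-2,2-dimethyloxirane
Product: 6 (6E)-8-(2,5-dimethoxy-3-methylphenyl)-2,6-dimethylocta-1,6-dien-3-ol
Conditions: Al(OiPr)3 (0.2 equiv), toluene, 110 °C
Reagents that add atoms: none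
Why: Aluminium-alkoxide-mediated epoxide-to-allylic-alcohol isomerisation (syn β-elimination from a methyl group) gives the 2-methylalk-1-en-3-ol needed for the rearrangement; its carbinol centre is racemic and is erased in step 7.

**Step 4**
Reactants: 7 (R)-malic acid
Product: 8 [(4R)-2,2-dimethyl-5-oxo-1,3-dioxolan-4-yl]acetic acid
Conditions: Me2C(OMe)2, p-TsOH·H2O (2 mol%), 23 °C
Reagents that add atoms: 2,2-dimethoxypropane, COC(C)(C)OC
Why: Acid-catalysed acetonide formation ties the α-hydroxy acid into a dioxolanone and leaves the β-carboxyl free; no bond to the (R) centre is touched.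

**Step 5**
Reactants: 6 (6E)-8-(2,5-dimethoxy-3-methylphenyl)-2,6-dimethylocta-1,6-dien-3-ol; 8 [(4R)-2,2-dimethyl-5-oxo-1,3-dioxolan-4-yl]acetic acid
Product: 9 (6E)-8-(2,5-dimethoxy-3-methylphenyl)-2,6-dimethylocta-1,6-dien-3-yl [(4R)-2,2-dimethyl-5-oxo-1,3-dioxolan-4-yl]acetate
Conditions: DCC, DMAP (10 mol%), CH2Cl2, 0 → 23 °C
Reagents that add atoms: none
Why: Steglich esterification of the free carboxyl with the secondary allylic alcohol gives a 1:1 epimer pair at the carbinol carbon, which converges in step 7.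

**Step 6**
Reactants: 9 (6E)-8-(2,5-dimethoxy-3-methylphenyl)-2,6-dimethylocta-1,6-dien-3-yl [(4R)-2,2-dimethyl-5-oxo-1,3-dioxolan-4-yl]acetate
Product: 10 (6E)-8-(2,5-dimethoxy-3-methylphenyl)-2,6-dimethylocta-1,6-dien-3-yl (3R)-3-hydroxy-4-(morpholin-4-yl)-4-oxobutanoate
Conditions: morpholine (2 equiv), THF, 23 °C
Reagents that add atoms: morpholine, C1COCCN1
Why: Aminolysis of the activated dioxolanone releases acetone and gives a tertiary α-hydroxy amide (which cannot close to an imide), while the hindered allylic ester is left alone.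

**Step 7**
Reactants: 10 (6E)-8-(2,5-dimethoxy-3-methylphenyl)-2,6-dimethylocta-1,6-dien-3-yl (3R)-3-hydroxy-4-(morpholin-4-yl)-4-oxobutanoate
Product: 13 (3R)-2-[(2E,6E)-8-(2,5-dimethoxy-3-methylphenyl)-2,6-dimethylocta-2,6-dien-1-yl]-3-hydroxy-4-(morpholin-4-yl)-4-oxobutanoic acid, via bis(trimethylsilyl) ketene acetal 11 (not isolated), via rearranged bis(trimethylsilyl) ester 12 (not isolated)
Conditions: LiN(SiMe3)2 (2.4 equiv), THF, −78 °C; Me3SiCl (3 equiv), −78 → 60 °C; then 1 M HCl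
Reagents that add atoms: none
Why: Ireland–Claisen [3,3]-sigmatropic rearrangement through a chair transition state with the chain equatorial forms the C8′–C9′ bond and the 6′E trisubstituted olefin; the malate carbinol is not involved, and the new CH(CO2H) centre is a mixture that is erased in step 8.

**Step 8**
Reactants: 13 (3R)-2-[(2E,6E)-8-(2,5-dimethoxy-3-methylphenyl)-2,6-dimethylocta-2,6-dien-1-yl]-3-hydroxy-4-(morpholin-4-yl)-4-oxobutanoic acid
Product: 15 (2R,5E,9E)-11-(2,5-dimethoxy-3-methylphenyl)-2-hydroxy-5,9-dimethyl-1-(morpholin-4-yl)undeca-5,9-dien-1-one, via Barton ester 14 (not isolated)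
Conditions: N-hydroxypyridine-2-thione, DCC, DMAP (cat.), CH2Cl2, 0 °C, dark; then t-BuSH, hν (tungsten lamp), 23 °C
Reagents that add atoms: none
Why: Barton reductive radical decarboxylation (thiohydroxamate ester, thiol as hydrogen donor) removes the extra carboxyl carbon and leaves C9′ as CH2; the β-hydroxy alkyl radical does not fragment or cyclise.

**Step 9**
Reactants: 15 (2R,5E,9E)-11-(2,5-dimethoxy-3-methylphenyl)-2-hydroxy-5,9-dimethyl-1-(morpholin-4-yl)undeca-5,9-dien-1-one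
Product: 16 (3R,6E,10E)-12-(2,5-dimethoxy-3-methylphenyl)-3-hydroxy-6,10-dimethyldodeca-6,10-dien-2-one
Conditions: MeMgBr (3.5 equiv), THF, 0 °C; aq. NH4Cl
Reagents that add atoms: methylmagnesium bromide, C[Mg]Br
Why: Acyl substitution of the morpholine amide proceeds through a chelated tetrahedral intermediate that collapses only on work-up, so the methyl ketone forms without over-addition and the α-centre stays an alkoxide-bearing, non-enolised carbon.

**Step 10**
Reactants: 16 (3R,6E,10E)-12-(2,5-dimethoxy-3-methylphenyl)-3-hydroxy-6,10-dimethyldodeca-6,10-dien-2-one; 17 5-bromo-2-methylpent-2-ene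
Product: 19 (6R,7R,10E,14E)-16-(2,5-dimethoxy-3-methylphenyl)-2,6,10,14-tetramethylhexadeca-2,10,14-triene-6,7-diol, via (4-methylpent-3-en-1-yl)magnesium bromide 18 (not isolated)
Conditions: Mg, THF, 40 °C (17 → 18, 3 equiv); then 16, THF, −78 → −20 °C; aq. NH4Cl
Reagents that add atoms: none
Why: Grignard addition under Cram-chelate control: the magnesium alkoxide of the C10′ hydroxyl chelates the ketone and the nucleophile enters from the face of the C10′ hydrogen, which sets C11′ as R (syn-diol) from the 10′R centre.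

**Step 11**
Reactants: 19 (6R,7R,10E,14E)-16-(2,5-dimethoxy-3-methylphenyl)-2,6,10,14-tetramethylhexadeca-2,10,14-triene-6,7-diol
Product: 20 2-[(2E,6E,10R,11R)-10,11-dihydroxy-3,7,11,15-tetramethylhexadeca-2,6,14-trien-1-yl]-6-methylcyclohexa-2,5-diene-1,4-dione
Conditions: (NH4)2Ce(NO3)6 (2.5 equiv), MeCN–H2O (2:1), 0 °C, 15 min
Reagents that add atoms: water, O
Why: Oxidative demethylation of the hydroquinone dimethyl ether by tetravalent cerium gives the p-quinone within minutes, faster than attack on the isolated olefins or the diol; no stereocentre is touched.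

**Compound list**
1 | geranyl chloride, (2E)-1-chloro-3,7-dimethylocta-2,6-diene | CC(C)=CCC/C(C)=C/CCl | starting material
2 | 3-[(3E)-5-chloro-3-methylpent-3-en-1-yl]-2,2-dimethyloxirane (racemic) | CC1(C)OC1CC/C(C)=C/CCl | intermediate
3 | 1-bromo-2,5-dimethoxy-3-methylbenzene | COc1cc(C)c(OC)c(Br)c1 | starting material
4 | (2,5-dimethoxy-3-methylphenyl)lithium | COc1cc(C)c(OC)c([Li])c1 | intermediate
5 | 3-[(3E)-5-(2,5-dimethoxy-3-methylphenyl)-3-methylpent-3-en-1-yl]-2,2-dimethyloxirane (racemic) | COc1cc(C)c(OC)c(C/C=C(C)/CCC2OC2(C)C)c1 | intermediate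
6 | (6E)-8-(2,5-dimethoxy-3-methylphenyl)-2,6-dimethylocta-1,6-dien-3-ol (racemic) | COc1cc(C)c(OC)c(C/C=C(C)/CCC(O)C(C)=C)c1 | intermediate
7 | (R)-malic acid, (2R)-2-hydroxybutanedioic acid | OC(=O)C[C@@H](O)C(O)=O | starting material
8 | [(4R)-2,2-dimethyl-5-oxo-1,3-dioxolan-4-yl]acetic acid | CC1(C)O[C@H](CC(O)=O)C(=O)O1 | intermediate
9 | (6E)-8-(2,5-dimethoxy-3-methylphenyl)-2,6-dimethylocta-1,6-dien-3-yl [(4R)-2,2-dimethyl-5-oxo-1,3-dioxolan-4-yl]acetate (epimers at the carbinol carbon) | COc1cc(C)c(OC)c(C/C=C(C)/CCC(OC(=O)C[C@H]2OC(C)(C)OC2=O)C(C)=C)c1 | intermediate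
10 | (6E)-8-(2,5-dimethoxy-3-methylphenyl)-2,6-dimethylocta-1,6-dien-3-yl (3R)-3-hydroxy-4-(morpholin-4-yl)-4-oxobutanoate (epimers at the carbinol carbon) | COc1cc(C)c(OC)c(C/C=C(C)/CCC(OC(=O)C[C@@H](O)C(=O)N2CCOCC2)C(C)=C)c1 | intermediate
11 | bis(trimethylsilyl) ketene acetal of 10 (O-silyl ketene acetal, hydroxyl also silylated) | COc1cc(C)c(OC)c(C/C=C(C)/CCC(OC(O[Si](C)(C)C)=C[C@@H](O[Si](C)(C)C)C(=O)N2CCOCC2)C(C)=C)c1 | intermediate
12 | trimethylsilyl (3R)-2-[(2E,6E)-8-(2,5-dimethoxy-3-methylphenyl)-2,6-dimethylocta-2,6-dien-1-yl]-4-(morpholin-4-yl)-4-oxo-3-[(trimethylsilyl)oxy]butanoate | COc1cc(C)c(OC)c(C/C=C(C)/CC/C=C(C)/CC(C(=O)O[Si](C)(C)C)[C@@H](O[Si](C)(C)C)C(=O)N2CCOCC2)c1 | intermediate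
13 | (3R)-2-[(2E,6E)-8-(2,5-dimethoxy-3-methylphenyl)-2,6-dimethylocta-2,6-dien-1-yl]-3-hydroxy-4-(morpholin-4-yl)-4-oxobutanoic acid (epimers at C2) | COc1cc(C)c(OC)c(C/C=C(C)/CC/C=C(C)/CC(C(O)=O)[C@@H](O)C(=O)N2CCOCC2)c1 | intermediate
14 | Barton ester of 13 (2-thioxopyridin-1(2H)-yl ester) | COc1cc(C)c(OC)c(C/C=C(C)/CC/C=C(C)/CC(C(=O)ON2C=CC=CC2=S)[C@@H](O)C(=O)N2CCOCC2)c1 | intermediate
15 | (2R,5E,9E)-11-(2,5-dimethoxy-3-methylphenyl)-2-hydroxy-5,9-dimethyl-1-(morpholin-4-yl)undeca-5,9-dien-1-one | COc1cc(C)c(OC)c(C/C=C(C)/CC/C=C(C)/CC[C@@H](O)C(=O)N2CCOCC2)c1 | intermediate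
16 | (3R,6E,10E)-12-(2,5-dimethoxy-3-methylphenyl)-3-hydroxy-6,10-dimethyldodeca-6,10-dien-2-one | COc1cc(C)c(OC)c(C/C=C(C)/CC/C=C(C)/CC[C@@H](O)C(C)=O)c1 | intermediate
17 | 5-bromo-2-methylpent-2-ene | CC(C)=CCCBr | starting material
18 | (4-methylpent-3-en-1-yl)magnesium bromide | CC(C)=CCC[Mg]Br | intermediate
19 | (6R,7R,10E,14E)-16-(2,5-dimethoxy-3-methylphenyl)-2,6,10,14-tetramethylhexadeca-2,10,14-triene-6,7-diol | COc1cc(C)c(OC)c(C/C=C(C)/CC/C=C(C)/CC[C@@H](O)[C@](C)(O)CCC=C(C)C)c1 | intermediate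
20 | 2-[(2E,6E,10R,11R)-10,11-dihydroxy-3,7,11,15-tetramethylhexadeca-2,6,14-trien-1-yl]-6-methylcyclohexa-2,5-diene-1,4-dione | CC(C)=CCC[C@@](C)(O)[C@H](O)CC/C(C)=C/CC/C(C)=C/CC1=CC(=O)C=C(C)C1=O | target

**Total step count:** 11.
**Longest linear sequence:** 10 steps (1 → 20 through steps 1–3 and 5–11; step 4 is the side branch).

**Steps most likely to fail and fallbacks**

Step 7 (Ireland–Claisen rearrangement on the unprotected β-hydroxy ester). Retro-aldol cleavage or β-elimination of the doubly deprotonated ester can compete before silylation. The fallback gives up the unprotected substrate and carries the hydroxyl as a robust silyl ether. It sets out from 10: TBSOTf and 2,6-lutidine give the tert-butyldimethylsilyl ether F1. LiN(iPr)2 and Me3SiCl at −78 °C give the trimethylsilyl ketene acetal F2, which rearranges on warming to the trimethylsilyl ester F3 and is hydrolysed on work-up to the silyl-protected acid F4. HF·pyridine in THF then removes the silyl ether, and the sequence comes back to the route at 13.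

Step 10 (facial selectivity of the Grignard addition to the free α-hydroxy ketone). If the magnesium alkoxide chelate gives a poor diastereomer ratio, the fallback switches to an α-alkoxy ketone, where the five-membered ether chelate is the classical high-selectivity case. It sets out from 15: NaH and 4-methoxybenzyl chloride in DMF give the 4-methoxybenzyl ether F5. MeMgBr converts the amide into the α-(4-methoxybenzyloxy) methyl ketone F6. Grignard reagent 18 in THF at −78 °C gives the protected tertiary alcohol F7 with the same facial sense. (NH4)2Ce(NO3)6 (5 equiv) in MeCN–H2O then removes the benzyl ether and oxidises the arene in one operation, so the sequence comes back to the route at 20.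

Step 11 (oxidation in the presence of the free vicinal diol). Tetravalent cerium can cleave 1,2-diols if the arene oxidation is not clearly faster. The fallback masks the diol during the oxidation. It sets out from 19: Me2C(OMe)2 and PPTS give the acetonide F8. (NH4)2Ce(NO3)6 in MeCN–H2O at 0 °C gives the quinone acetonide F9. Aqueous 80% AcOH at 40 °C releases the diol, and the sequence comes back to the route at 20.

**Further compounds**
F1 | step 7 | (6E)-8-(2,5-dimethoxy-3-methylphenyl)-2,6-dimethylocta-1,6-dien-3-yl (3R)-3-[(tert-butyldimethylsilyl)oxy]-4-(morpholin-4-yl)-4-oxobutanoate | COc1cc(C)c(OC)c(C/C=C(C)/CCC(OC(=O)C[C@@H](O[Si](C)(C)C(C)(C)C)C(=O)N2CCOCC2)C(C)=C)c1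
F2 | step 7 | trimethylsilyl ketene acetal of F1 | COc1cc(C)c(OC)c(C/C=C(C)/CCC(OC(O[Si](C)(C)C)=C[C@@H](O[Si](C)(C)C(C)(C)C)C(=O)N2CCOCC2)C(C)=C)c1
F3 | step 7 | trimethylsilyl (3R)-3-[(tert-butyldimethylsilyl)oxy]-2-[(2E,6E)-8-(2,5-dimethoxy-3-methylphenyl)-2,6-dimethylocta-2,6-dien-1-yl]-4-(morpholin-4-yl)-4-oxobutanoate | COc1cc(C)c(OC)c(C/C=C(C)/CC/C=C(C)/CC(C(=O)O[Si](C)(C)C)[C@@H](O[Si](C)(C)C(C)(C)C)C(=O)N2CCOCC2)c1
F4 | step 7 | (3R)-3-[(tert-butyldimethylsilyl)oxy]-2-[(2E,6E)-8-(2,5-dimethoxy-3-methylphenyl)-2,6-dimethylocta-2,6-dien-1-yl]-4-(morpholin-4-yl)-4-oxobutanoic acid | COc1cc(C)c(OC)c(C/C=C(C)/CC/C=C(C)/CC(C(O)=O)[C@@H](O[Si](C)(C)C(C)(C)C)C(=O)N2CCOCC2)c1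
F5 | step 10 | (2R,5E,9E)-11-(2,5-dimethoxy-3-methylphenyl)-2-[(4-methoxybenzyl)oxy]-5,9-dimethyl-1-(morpholin-4-yl)undeca-5,9-dien-1-one | COc1cc(C)c(OC)c(C/C=C(C)/CC/C=C(C)/CC[C@@H](OCc2ccc(OC)cc2)C(=O)N2CCOCC2)c1
F6 | step 10 | (3R,6E,10E)-12-(2,5-dimethoxy-3-methylphenyl)-3-[(4-methoxybenzyl)oxy]-6,10-dimethyldodeca-6,10-dien-2-one | COc1cc(C)c(OC)c(C/C=C(C)/CC/C=C(C)/CC[C@@H](OCc2ccc(OC)cc2)C(C)=O)c1
F7 | step 10 | (6R,7R,10E,14E)-16-(2,5-dimethoxy-3-methylphenyl)-7-[(4-methoxybenzyl)oxy]-2,6,10,14-tetramethylhexadeca-2,10,14-trien-6-ol | COc1cc(C)c(OC)c(C/C=C(C)/CC/C=C(C)/CC[C@@H](OCc2ccc(OC)cc2)[C@](C)(O)CCC=C(C)C)c1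
F8 | step 11 | (4R,5R)-4-[(3E,7E)-9-(2,5-dimethoxy-3-methylphenyl)-3,7-dimethylnona-3,7-dien-1-yl]-2,2,5-trimethyl-5-(4-methylpent-3-en-1-yl)-1,3-dioxolane | COc1cc(C)c(OC)c(C/C=C(C)/CC/C=C(C)/CC[C@H]2OC(C)(C)O[C@]2(C)CCC=C(C)C)c1
F9 | step 11 | 2-{(2E,6E)-3,7-dimethyl-9-[(4R,5R)-2,2,5-trimethyl-5-(4-methylpent-3-en-1-yl)-1,3-dioxolan-4-yl]nona-2,6-dien-1-yl}-6-methylcyclohexa-2,5-diene-1,4-dione | O=C1C=C(C)C(=O)C(C/C=C(C)/CC/C=C(C)/CC[C@H]2OC(C)(C)O[C@]2(C)CCC=C(C)C)=C1
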